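## Structural features

The target is a C27 apocarotenoid diol. Its core is a 2,4,5,6,7,7a-hexahydro-1-benzofuran: a cyclohexane ring (C1 gem-dimethyl, C3 secondary hydroxyl, C5 quaternary O-bearing methyl carbon) fused through C5 and C6 to a 2,5-dihydrofuran ring (O, C5, C6=C7, C8). C8 carries the chain C9–C10′, a hexaene with methyl groups on C9, C13 and C13′ that ends in the primary allylic alcohol C10′. The C9=C10 bond is Z (C8 and C11 cis) and the other five chain alkenes are E. There are three stereocentres: C3 (S), C5 (R) and C8 (S). C3 and C5 are 1,3 to each other through C4, with the hydroxyl on the face of the C5 methyl group and trans to the ring oxygen. C5 and C8 are 1,3 to each other across the ether oxygen, with the C5 methyl group and C9 on the same face of the dihydrofuran. C8 is a doubly allylic ether carbon, so acid can ionise C8–O and epimerise or open the ring. The Z alkene beside it and the hexaene rule out any clean-up by iodine, light, heat or strong acid. The real difficulty is the quaternary ether carbon C5 and its relation to C8 across oxygen, for which the skeleton has no built-in bias. The key step uses the fact that the C3 oxygen is 1,3 to C5 through C4H2 while C5 is allylic to C6=C7 and tied through oxygen to C8. This is the pattern left by a Prins reaction of a C3 aldehyde with the C4=C5 end of a C4=C5–C6=C7 diene, terminated by the C8 oxygen, so both rings can be closed from an open chain.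

## Logic of the disconnections

34 ⇒ 33. No skeletal bond is cut; the C10′ alcohol is taken back to the ethyl ester. The ester is the group that stabilises the olefination reagent one step earlier, so it costs nothing extra. The forward step must be a clean 1,2-reduction in the presence of the hexaene and the free C3 hydroxyl.

33 ⇒ 26 + 31. The C11=C12 double bond is cut. This is the E-disubstituted alkene next to the bicyclic fragment, and cutting it removes the whole polyene in one stroke, so the light- and acid-sensitive chain exists for only two steps. The bicyclic partner is the electrophile (C11 aldehyde), which keeps acid away from the C8 ether. The forward step must give E at C11=C12 without base-induced loss of the Z geometry at C9=C10.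

31 ⇒ 30 ⇒ 29 ⇒ 28 ⇒ 27. The C12–P bond, the C12–Br bond, the C12 oxidation level and finally the C11′=C12′ double bond are removed in turn. This reduces the chain reagent to the symmetrical dialdehyde 27. The demand lies on the first forward step, which must olefinate only one of two equivalent aldehydes.

26 ⇒ 25 ⇒ 24. Only the C11 oxidation level and the C11 O–Si bond change. This brings the sensitive Z-enal back to a silyl-protected allylic alcohol that can be carried through the C3 adjustment. The forward oxidation must distinguish the allylic primary alcohol from the C3 secondary alcohol and must not isomerise C9=C10.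

24 ⇒ 23 ⇒ 22 ⇒ 21. The C3–H bond is cut (ketone) and the C3 configuration is exchanged. The ring closure in 20 ⇒ 21 places the C3 oxygen equatorial, cis to the C5 oxygen, which is the epimer of the target. Passing through 23 removes this relay centre and lets a bulky hydride reset it. The forward reduction must attack C3 from the face opposite the two syn-axial methyl groups on C1 and C5.

21 ⇒ 20. The C3–C4 bond and the C5–O bond are cut, which opens both rings and removes the stereocentres C3 and C5. What remains is an open-chain diene aldehyde with a single stereocentre (C8). The forward step must control the aldehyde face by a chiral acid, relay it to C5 through a chair, and do so without ionising the C8–O bond.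

20 ⇒ 19. Only the C3 oxidation level changes. The aldehyde is unmasked last, from a primary triethylsilyl ether, so the reactive aldehyde–diene pair is never stored and no third kind of protecting group is needed. The forward oxidation must leave the secondary triethylsilyl ether on C8 intact.

19 ⇒ 15 + 16. The C5–C6 bond is cut, which removes the isopropenyl group and leaves an alkenyl iodide. The gain is that the diene geometry is reduced to the geometry of one iodoalkene. The forward coupling must proceed with retention at C6 on a carbon flanked by the quaternary C1.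

15 ⇒ 14 ⇒ 12. The two O–Si bonds, the C6–I and C7–H bonds are removed and C3 returns to the ester level. One alkyne then encodes the trisubstituted alkene. The forward step must add hydride and aluminium trans across the alkyne with aluminium on C6, and reduce the ester in the same operation.

12 ⇒ 4 + 10. The C7–C8 bond is cut; this is the only bond formed at the sole stereocentre that is set from outside. It divides the precursor into two small achiral pieces. The forward addition must be enantioselective on a Z-enal (Si face) and must tolerate the ester.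

10 ⇒ 8 ⇒ 7 ⇒ 5. The C8–C9 bond (formyl group), the O–Si bond and the C9–I and C10–H bonds are removed. The Z geometry of C9=C10 is traced back to a trans-hydroalumination–iodination of 5. The demand is retention of geometry in the alkenyllithium and no 1,4-migration of silicon from oxygen to carbon, which is why the silyl group on C11 is the bulky one.

4 ⇒ 3 ⇒ 1. The C6≡C7 bond is cut back to an aldehyde and then to the vinyl group of 1. The quaternary C1 is bought in. The forward homologation must work on a hindered, non-enolisable aldehyde beside an ester.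

## Other disconnections considered

Alternative 1: The cut is C5–O and C4–C5 of the oxygen ring alone. In the forward direction Cu(acac)2 would decompose diazoketone A2 to a copper carbenoid at C5, the allyl ether oxygen on C8 would add to it to give a five-membered oxonium ylide, and a [2,3]-shift would move the allyl group from oxygen to C5, giving furanone A1. In its favour: the reaction type is well established for such furanones, runs under neutral conditions, and sets the quaternary C5 relative to C8 by substrate control with the allyl group trans to the C8 substituent, which is the relation needed. On precedent and on mildness toward the C8 ether it is better than the chosen plan, and it needs no chiral catalyst for C5. Against it here: A1 holds only the heterocycle. C1 with its two methyl groups and C2 are absent, C3 has no oxygen, C6 is a ketone that must be joined to a quaternary C1 while flanked by the quaternary C5, the C6=C7 alkene must then be regenerated regioselectively, and the silylalkyne must be turned into the Z-trisubstituted C9=C10 alkene by a regio- and stereocontrolled carbometalation. The chosen plan closes both rings and sets two centres in one step. Alternative 1 closes one ring and leaves the harder carbocycle to many further steps, so on step economy the chosen plan is clearly ahead.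

Alternative 2: The cut is both C–O bonds of the dihydrofuran (C5–O and C8–O), leading back to the monocyclic triene ester A4 with C3 already in place. In the forward direction sensitised singlet oxygen would add across C5 and C8 of the C5=C6–C7=C8 diene to give endoperoxide A5, and PPh3 in the same pot would remove one oxygen and close O–C8 with inversion at C8, giving A3. In its favour: the C3 centre is bought in with the natural configuration, so no inversion is needed. The cycloaddition is suprafacial and the ring contraction is stereospecific, so C8 follows from C5. A4 is a short distance from the known hydroxy-trimethylcyclohexanone building blocks. On step count and on the C3 centre it is better than the chosen plan. Against it here: the C5 face is chosen only by the remote C3 substituent. Singlet oxygen can also react by the ene mode at C4–H or C18–H. The endoperoxide can rearrange to a hydroxy enone under base. Inversion at C8 competes with ionisation at this allylic carbon. The 9Z dienoate must be made geometrically pure first. The chosen plan puts the decisive C5/C8 relation under a tunable catalyst; alternative 2 leaves it to a weak 1,3-bias followed by a stereospecific step. Mechanistically both depend on one demanding oxygen-transfer or cation event at an allylic ether. Alternative 2 is the shorter plan; the chosen plan offers the firmer handle on C5.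

Alternative 3: The cut is O–C8 and C8–H, leading back to the enyne diol A7, in which C3 and C5 are already set and C7≡C8 is an alkyne. In the forward direction (Ph3P)AuNTf2 would make the C5 hydroxyl add to C8 (5-endo-dig). A chiral 3,3′-diaryl binaphthyl hydrogen phosphate would ionise the C6 hydroxyl to a conjugated oxocarbenium ion, and a Hantzsch ester would deliver hydride to C8 within the chiral ion pair, giving A6. In its favour: the carbocycle and its two centres come from known chemistry with no C3 inversion. The side chain is attached convergently as an acetylide. C8 is set last and under catalyst control, and the conditions are milder than a strong confined acid. It is the equal of the chosen plan in using catalyst control for the C5/C8 relation and better in having no relay centre to correct. Against it here: the cation is delocalised over C8, C6 and C10, so hydride can also arrive at C6 or C10. Face control of a carbon-only oxocarbenium by a chiral phosphate is less secure than for iminium ions. The tertiary C5 alcohol must be made with the correct relation to C3 beforehand. The acetylide must add to a ketone flanked by two fully substituted carbons. In step economy the two plans are close; alternative 3 buys the six-membered ring, while the chosen plan builds both rings and C5 in one step from a simple chain.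

Key step: step 11

Remark: carotenoid numbering (C1–C11, then C12–C10′) is used for positions; TBDPS = tert-butyldiphenylsilyl, TES = triethylsilyl; C9=C10 is taken as Z, exactly as drawn in the target. For the two chiral catalysts (ProPhenol in step 6, imidodiphosphorimidate in step 11) the route fixes the face that must be attacked; the (S,S)-ProPhenol ligand is the expected antipode, and the antipode of each catalyst is to be confirmed on the first run.

## Route

Step 1
Reactants: 1 methyl 3,3-dimethylpent-4-enoate
Product: 3 methyl 3,3-dimethyl-4-oxobutanoate, via secondary ozonide 2 (not isolated)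
Conditions: O3, CH2Cl2, −78 °C; Me2S, −78 °C to rt
Reagents that add atoms: ozone, [O-][O+]=O
Why: Ozonolysis cleaves the monosubstituted alkene to the aldehyde; the quaternary carbon beside it rules out enolisation and the ester is inert to the reductive work-up.

Step 2
Reactants: 3 methyl 3,3-dimethyl-4-oxobutanoate
Product: 4 methyl 3,3-dimethylpent-4-ynoate
Conditions: dimethyl (1-diazo-2-oxopropyl)phosphonate, K2CO3, MeOH, 0 °C to rt
Reagents that add atoms: dimethyl (1-diazo-2-oxopropyl)phosphonate, CC(=O)C(=[N+]=[N-])P(=O)(OC)OC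
Why: Seyferth–Gilbert homologation with the Ohira–Bestmann reagent turns a non-enolisable aldehyde into the terminal alkyne; in K2CO3/MeOH a methyl ester can only exchange with itself.

Step 3
Reactants: 5 but-2-yn-1-ol
Product: 7 (2Z)-3-iodobut-2-en-1-ol, via cyclic sodium alkenylalanate 6 (not isolated)
Conditions: NaAlH2(OCH2CH2OCH3)2, THF, 0 °C to rt; EtOAc; I2, THF, −78 to 0 °C
Reagents that add atoms: iodine, II
Why: Alkoxide-directed trans-hydroalumination of a propargylic alcohol puts aluminium on the distal carbon and hydride on the proximal one from opposite faces; iodinolysis with retention gives the Z-iodoalkene that later becomes the Z C9=C10 bond.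

Step 4
Reactants: 7 (2Z)-3-iodobut-2-en-1-ol
Product: 8 tert-butyl{[(2Z)-3-iodobut-2-en-1-yl]oxy}diphenylsilane
Conditions: t-BuPh2SiCl, imidazole, CH2Cl2, 0 °C to rt
Reagents that add atoms: tert-butyl(chloro)diphenylsilane, CC(C)(C)[Si](Cl)(c1ccccc1)c1ccccc1
Why: Standard silylation of a primary alcohol; the bulky TBDPS group is chosen because it resists 1,4-migration from oxygen to carbon in the alkenyllithium of step 5 and survives all desilylations before step 15.

Step 5
Reactants: 8 tert-butyl{[(2Z)-3-iodobut-2-en-1-yl]oxy}diphenylsilane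
Product: 10 (2Z)-4-(TBDPS-oxy)-2-methylbut-2-enal, via Z-alkenyllithium 9 (not isolated)
Conditions: t-BuLi (2.1 equiv), Et2O, −78 °C; DMF, −78 °C; AcOH, then H2O
Reagents that add atoms: N,N-dimethylformamide, CN(C)C=O
Why: Iodine–lithium exchange keeps the alkene geometry and formylation of the alkenyllithium with DMF gives the Z-enal; the low temperature and the acetic acid quench protect the Z geometry.

Step 6
Reactants: 4 methyl 3,3-dimethylpent-4-ynoate; 10 (2Z)-4-(TBDPS-oxy)-2-methylbut-2-enal
Product: 12 methyl (6R,7Z)-9-(TBDPS-oxy)-6-hydroxy-3,3,7-trimethylnon-7-en-4-ynoate, via methylzinc acetylide 11 (not isolated)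
Conditions: Me2Zn, ProPhenol ligand (20 mol %, antipode as in the remark), Ph3P=O (40 mol %), toluene, 0 to 4 °C; aq. NH4Cl
Reagents that add atoms: none
Why: Catalytic asymmetric alkynylation of an enal by a dinuclear zinc–ProPhenol complex; the acetylide adds to the Si face of the aldehyde and gives the R carbinol, which is C8 of the target; the ester is inert to Me2Zn under these conditions.

Step 7
Reactants: 12 methyl (6R,7Z)-9-(TBDPS-oxy)-6-hydroxy-3,3,7-trimethylnon-7-en-4-ynoate
Product: 14 (4Z,6S,7Z)-9-(TBDPS-oxy)-4-iodo-3,3,7-trimethylnona-4,7-diene-1,6-diol, via cyclic sodium alkenylalanate 13 (not isolated)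
Conditions: NaAlH2(OCH2CH2OCH3)2 (4 equiv), THF, 0 °C to rt; EtOAc; I2, −78 to 0 °C
Reagents that add atoms: iodine, II
Why: The aluminium hydride reduces the ester to the primary alkoxide and, directed by the C8 alkoxide, adds trans across the alkyne (Al on C6, H on C7); iodinolysis with retention leaves iodine cis to C8, the geometry that later lets the C8 oxygen reach C5.

Step 8
Reactants: 14 (4Z,6S,7Z)-9-(TBDPS-oxy)-4-iodo-3,3,7-trimethylnona-4,7-diene-1,6-diol
Product: 15 (4Z,6S,7Z)-9-(TBDPS-oxy)-4-iodo-3,3,7-trimethyl-1,6-bis(TES-oxy)nona-4,7-diene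
Conditions: Et3SiCl, imidazole, DMAP (cat.), CH2Cl2, 0 °C to rt
Reagents that add atoms: chlorotriethylsilane, CC[Si](Cl)(CC)CC
Why: Both hydroxyl groups are silylated under standard conditions; the primary TES ether is a latent aldehyde (step 10) and the secondary one is the group transferred in the key step.

Step 9
Reactants: 15 (4Z,6S,7Z)-9-(TBDPS-oxy)-4-iodo-3,3,7-trimethyl-1,6-bis(TES-oxy)nona-4,7-diene; 16 2-bromopropene
Product: 19 (4E,6S,7Z)-9-(TBDPS-oxy)-3,3,7-trimethyl-4-(prop-1-en-2-yl)-1,6-bis(TES-oxy)nona-4,7-diene, via isopropenylmagnesium bromide 17 (not isolated), via isopropenylzinc chloride 18 (not isolated)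
Conditions: 16, Mg, THF; ZnCl2, THF, 0 °C; then 15, Pd[P(t-Bu)3]2 (5 mol %), THF, rt to 45 °C
Reagents that add atoms: none
Why: Negishi coupling of an alkenyl iodide with an alkenylzinc halide proceeds with retention at C6, so C8 stays cis to the new isopropenyl group; a small zinc nucleophile and a bulky electron-rich zerovalent palladium catalyst are chosen because C6 is flanked by the quaternary C1.

Step 10
Reactants: 19 (4E,6S,7Z)-9-(TBDPS-oxy)-3,3,7-trimethyl-4-(prop-1-en-2-yl)-1,6-bis(TES-oxy)nona-4,7-diene
Product: 20 (4E,6S,7Z)-9-(TBDPS-oxy)-3,3,7-trimethyl-4-(prop-1-en-2-yl)-6-(TES-oxy)nona-4,7-dienal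
Conditions: (COCl)2, DMSO, CH2Cl2, −78 to −40 °C; Et3N, −78 to 0 °C
Reagents that add atoms: none
Why: Under Swern conditions a primary TES ether is attacked by the chlorosulfonium salt and oxidised directly to the aldehyde, while the secondary TES and the TBDPS ethers are too hindered to react; C3 is freed without a third protecting group and 20 is used at once.

Step 11
Reactants: 20 (4E,6S,7Z)-9-(TBDPS-oxy)-3,3,7-trimethyl-4-(prop-1-en-2-yl)-6-(TES-oxy)nona-4,7-dienal
Product: 21 tert-butyl{[(2Z)-3-[(2S,6R,7aR)-4,4,7a-trimethyl-6-(TES-oxy)-2,4,5,6,7,7a-hexahydro-1-benzofuran-2-yl]but-2-en-1-yl]oxy}diphenylsilane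
Conditions: BINOL-derived imidodiphosphorimidate Brønsted acid with 3,3′-bis[3,5-bis(trifluoromethyl)phenyl] groups and N-SO2CF3 groups (5 mol %, antipode as in the remark), toluene, 4 Å molecular sieves, −78 °C; Et3N at −78 °C
Reagents that add atoms: none
Why: Proposed new method: the chiral acid (as its silylated form after the first turnover) activates the C3 aldehyde as an oxocarbenium ion, and C4, the unsubstituted end of the twisted diene, attacks it through a chair, which closes the cyclohexane ring in the 6-endo-trig mode with respect to C4=C5 and with the carbonyl oxygen outside the ring. The silyl ether oxygen on C8, held beside C5 by the C6=C7 geometry, adds to C5 anti to the forming C3–C4 bond, which closes the dihydrofuran ring in the 5-exo-trig mode with respect to C4=C5 (equivalent to capture of the C5 end of the developing C5–C6–C7 allyl cation). The silyloxonium ion so formed passes Et3Si+ to the counter-anion and on to the next aldehyde, which leaves the C3 oxygen silylated, closes the catalytic cycle and makes the step an isomerisation. The closest known reaction types are acid-promoted Prins cyclisations of aldehydes onto 1,1-disubstituted alkenes and dienes with oxygen trapping, and asymmetric Prins and carbonyl–ene cyclisations catalysed by confined chiral Brønsted acids; new here are the diene as nucleophile, the silyl ether as terminating group and catalyst control over a quaternary ether carbon. C3 is set by the catalyst, which exposes one face of the oxocarbenium ion inside its pocket. C5 is set by relay through the chair: the C3 silyloxy group is equatorial because an axial one would meet the axial methyl groups on C1 and C5, and the oxygen enters C5 equatorially with the C5 methyl group axial, so the C3 and C5 oxygens come out cis (3R,5R). C8 is preset and untouched because its C–O bond is never broken. The step needs attack by C4 and not C7 (secured by the free CH2 terminus, the six-membered chair and the gem-dimethyl group on C1), activation of the aldehyde and not ionisation of the doubly allylic C8–O bond (secured by −78 °C, the non-nucleophilic confined anion and the low basicity of the hindered silyl ether), and termination by oxygen and not by proton loss (secured by the cis placing of C8 and C5 across C6=C7).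

Step 12
Reactants: 21 tert-butyl{[(2Z)-3-[(2S,6R,7aR)-4,4,7a-trimethyl-6-(TES-oxy)-2,4,5,6,7,7a-hexahydro-1-benzofuran-2-yl]but-2-en-1-yl]oxy}diphenylsilane
Product: 22 (2S,6R,7aR)-2-[(2Z)-4-(TBDPS-oxy)but-2-en-2-yl]-4,4,7a-trimethyl-2,4,5,6,7,7a-hexahydro-1-benzofuran-6-ol
Conditions: HF·pyridine, pyridine, THF, 0 °C
Reagents that add atoms: none
Why: Pyridine-buffered HF removes the secondary TES ether much faster than the primary TBDPS ether, and the buffered medium is too weakly acidic to ionise the C8–O bond.

Step 13
Reactants: 22 (2S,6R,7aR)-2-[(2Z)-4-(TBDPS-oxy)but-2-en-2-yl]-4,4,7a-trimethyl-2,4,5,6,7,7a-hexahydro-1-benzofuran-6-ol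
Product: 23 (2S,7aR)-2-[(2Z)-4-(TBDPS-oxy)but-2-en-2-yl]-4,4,7a-trimethyl-2,4,5,7a-tetrahydro-1-benzofuran-6(7H)-one
Conditions: Dess–Martin periodinane, pyridine, CH2Cl2, 0 °C to rt
Reagents that add atoms: none
Why: Dess–Martin oxidation of the secondary alcohol under buffered conditions gives the ketone and erases the relay centre C3; strong base is avoided because the product is a β-alkoxy ketone that could open by elimination.

Step 14
Reactants: 23 (2S,7aR)-2-[(2Z)-4-(TBDPS-oxy)but-2-en-2-yl]-4,4,7a-trimethyl-2,4,5,7a-tetrahydro-1-benzofuran-6(7H)-one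
Product: 24 (2S,6S,7aR)-2-[(2Z)-4-(TBDPS-oxy)but-2-en-2-yl]-4,4,7a-trimethyl-2,4,5,6,7,7a-hexahydro-1-benzofuran-6-ol
Conditions: LiBH(s-Bu)3, THF, −78 °C; H2O
Reagents that add atoms: none
Why: In the only chair open to 23 the C5 methyl group is axial and syn to the axial C1 methyl group, so the bulky hydride reaches C3 only along the equatorial path and gives the axial alcohol cis to the C5 methyl group (3S); at −78 °C reduction is faster than enolisation.

Step 15
Reactants: 24 (2S,6S,7aR)-2-[(2Z)-4-(TBDPS-oxy)but-2-en-2-yl]-4,4,7a-trimethyl-2,4,5,6,7,7a-hexahydro-1-benzofuran-6-ol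
Product: 25 (2S,6S,7aR)-2-[(2Z)-4-hydroxybut-2-en-2-yl]-4,4,7a-trimethyl-2,4,5,6,7,7a-hexahydro-1-benzofuran-6-ol
Conditions: Bu4NF, THF, 0 °C to rt
Reagents that add atoms: none
Why: Fluoride cleaves the remaining silyl ether; the diol carries no group that is sensitive to the basic medium.

Step 16
Reactants: 25 (2S,6S,7aR)-2-[(2Z)-4-hydroxybut-2-en-2-yl]-4,4,7a-trimethyl-2,4,5,6,7,7a-hexahydro-1-benzofuran-6-ol
Product: 26 (2Z)-3-[(2S,6S,7aR)-6-hydroxy-4,4,7a-trimethyl-2,4,5,6,7,7a-hexahydro-1-benzofuran-2-yl]but-2-enal
Conditions: MnO2, CH2Cl2, rt, dark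
Reagents that add atoms: none
Why: MnO2 oxidises only the allylic primary alcohol and leaves the saturated secondary C3 alcohol; short contact in the dark limits Z to E isomerisation of the enal.

Step 17
Reactants: 27 (2E,4E,6E)-2,7-dimethylocta-2,4,6-trienedial
Product: 28 ethyl (2E,4E,6E,8E)-4,9-dimethyl-10-oxodeca-2,4,6,8-tetraenoate
Conditions: Ph3P=CHCO2Et (1.0 equiv, added slowly), CH2Cl2, 0 °C to rt
Reagents that add atoms: ethyl (triphenylphosphoranylidene)acetate, CCOC(=O)C=P(c1ccccc1)(c1ccccc1)c1ccccc1
Why: Wittig reaction of a stabilised ylide gives the E enoate; slow addition of one equivalent of ylide to an excess of the symmetrical dialdehyde favours mono-olefination, and unchanged 27 is recovered.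

Step 18
Reactants: 28 ethyl (2E,4E,6E,8E)-4,9-dimethyl-10-oxodeca-2,4,6,8-tetraenoate
Product: 29 ethyl (2E,4E,6E,8E)-10-hydroxy-4,9-dimethyldeca-2,4,6,8-tetraenoate
Conditions: NaBH4, EtOH/THF, −20 °C
Reagents that add atoms: none
Why: NaBH4 reduces the conjugated aldehyde by 1,2-addition far faster than it touches the ester or the polyene.

Step 19
Reactants: 29 ethyl (2E,4E,6E,8E)-10-hydroxy-4,9-dimethyldeca-2,4,6,8-tetraenoate
Product: 30 ethyl (2E,4E,6E,8E)-10-bromo-4,9-dimethyldeca-2,4,6,8-tetraenoate
Conditions: PBr3, pyridine (cat.), Et2O, −10 °C, dark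
Reagents that add atoms: phosphorus tribromide, BrP(Br)Br
Why: PBr3 converts the primary allylic alcohol into the bromide; the conjugated primary bromide is the favoured allylic isomer and is used without storage.

Step 20
Reactants: 30 ethyl (2E,4E,6E,8E)-10-bromo-4,9-dimethyldeca-2,4,6,8-tetraenoate
Product: 31 ethyl (2E,4E,6E,8E)-10-(diethoxyphosphoryl)-4,9-dimethyldeca-2,4,6,8-tetraenoate
Conditions: P(OEt)3, toluene, 100 °C
Reagents that add atoms: triethyl phosphite, CCOP(OCC)OCC
Why: Michaelis–Arbuzov reaction of the allylic bromide with triethyl phosphite gives the phosphonate with loss of bromoethane.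

Step 21
Reactants: 26 (2Z)-3-[(2S,6S,7aR)-6-hydroxy-4,4,7a-trimethyl-2,4,5,6,7,7a-hexahydro-1-benzofuran-2-yl]but-2-enal; 31 ethyl (2E,4E,6E,8E)-10-(diethoxyphosphoryl)-4,9-dimethyldeca-2,4,6,8-tetraenoate
Product: 33 ethyl (2E,4E,6E,8E,10E,12Z)-13-[(2S,6S,7aR)-6-hydroxy-4,4,7a-trimethyl-2,4,5,6,7,7a-hexahydro-1-benzofuran-2-yl]-4,9-dimethyltetradeca-2,4,6,8,10,12-hexaenoate, via sodium phosphonate carbanion 32 (not isolated)
Conditions: 31, NaN(SiMe3)2, THF, −78 °C; then 26, −78 to 0 °C, dark
Reagents that add atoms: none
Why: Horner–Wadsworth–Emmons olefination: the delocalised, weakly basic phosphonate carbanion adds reversibly to the enal and funnels to the E alkene at C11=C12; it does not deprotonate the C3 hydroxyl, and using the preformed anion with no excess base protects the Z-enal and C8 from γ-deprotonation.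

Step 22
Reactants: 33 ethyl (2E,4E,6E,8E,10E,12Z)-13-[(2S,6S,7aR)-6-hydroxy-4,4,7a-trimethyl-2,4,5,6,7,7a-hexahydro-1-benzofuran-2-yl]-4,9-dimethyltetradeca-2,4,6,8,10,12-hexaenoate
Product: 34 (2E,4E,6E,8E,10E,12Z)-13-[(2S,6S,7aR)-6-hydroxy-4,4,7a-trimethyl-2,4,5,6,7,7a-hexahydro-1-benzofuran-2-yl]-4,9-dimethyltetradeca-2,4,6,8,10,12-hexaen-1-ol
Conditions: i-Bu2AlH (3.5 equiv), CH2Cl2, −78 °C; aq. KNaC4H4O6, dark
Reagents that add atoms: none
Why: i-Bu2AlH at low temperature reduces the conjugated ester by 1,2-addition to the primary allylic alcohol without touching the polyene or the allylic ether; one equivalent is consumed by the C3 hydroxyl.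

## Compound list

1 | methyl 3,3-dimethylpent-4-enoate | COC(=O)CC(C)(C)C=C | starting material
2 | methyl 3-methyl-3-(1,2,4-trioxolan-3-yl)butanoate (secondary ozonide) | COC(=O)CC(C)(C)C1OCOO1 | intermediate
3 | methyl 3,3-dimethyl-4-oxobutanoate | COC(=O)CC(C)(C)C=O | intermediate
4 | methyl 3,3-dimethylpent-4-ynoate | COC(=O)CC(C)(C)C#C | intermediate
5 | but-2-yn-1-ol | CC#CCO | starting material
6 | sodium 2,2-bis(2-methoxyethoxy)-3-methyl-2,5-dihydro-1,2-oxaaluminol-2-uide (cyclic alkenylalanate) | [Na+].CC1=CCO[Al-]1(OCCOC)OCCOC | intermediate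
7 | (2Z)-3-iodobut-2-en-1-ol | C/C(I)=C/CO | intermediate
8 | tert-butyl{[(2Z)-3-iodobut-2-en-1-yl]oxy}diphenylsilane | C/C(I)=C/CO[Si](c1ccccc1)(c1ccccc1)C(C)(C)C | intermediate
9 | [(2E)-4-(TBDPS-oxy)but-2-en-2-yl]lithium | C/C([Li])=C/CO[Si](c1ccccc1)(c1ccccc1)C(C)(C)C | intermediate
10 | (2Z)-4-(TBDPS-oxy)-2-methylbut-2-enal | C/C(C=O)=C/CO[Si](c1ccccc1)(c1ccccc1)C(C)(C)C | intermediate
11 | (5-methoxy-3,3-dimethyl-5-oxopent-1-yn-1-yl)(methyl)zinc | C[Zn]C#CC(C)(C)CC(=O)OC | intermediate
12 | methyl (6R,7Z)-9-(TBDPS-oxy)-6-hydroxy-3,3,7-trimethylnon-7-en-4-ynoate | C/C(=C/CO[Si](c1ccccc1)(c1ccccc1)C(C)(C)C)[C@@H](O)C#CC(C)(C)CC(=O)OC | intermediate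
13 | disodium cyclic alkenylalanate of the reduced substrate (Al on C6 and bound to the C8 oxygen in a five-membered ring, two 2-methoxyethoxy ligands, C3 oxygen as alkoxide) | [Na+].[Na+].C/C(=C/CO[Si](c1ccccc1)(c1ccccc1)C(C)(C)C)[C@@H]1C=C(C(C)(C)CC[O-])[Al-](OCCOC)(OCCOC)O1 | intermediate
14 | (4Z,6S,7Z)-9-(TBDPS-oxy)-4-iodo-3,3,7-trimethylnona-4,7-diene-1,6-diol | C/C(=C/CO[Si](c1ccccc1)(c1ccccc1)C(C)(C)C)[C@@H](O)/C=C(\I)C(C)(C)CCO | intermediate
15 | (4Z,6S,7Z)-9-(TBDPS-oxy)-4-iodo-3,3,7-trimethyl-1,6-bis(TES-oxy)nona-4,7-diene | C/C(=C/CO[Si](c1ccccc1)(c1ccccc1)C(C)(C)C)[C@@H](O[Si](CC)(CC)CC)/C=C(\I)C(C)(C)CCO[Si](CC)(CC)CC | intermediate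
16 | 2-bromopropene | C=C(C)Br | starting material
17 | isopropenylmagnesium bromide | C=C(C)[Mg]Br | intermediate
18 | isopropenylzinc chloride | C=C(C)[Zn]Cl | intermediate
19 | (4E,6S,7Z)-9-(TBDPS-oxy)-3,3,7-trimethyl-4-(prop-1-en-2-yl)-1,6-bis(TES-oxy)nona-4,7-diene | C/C(=C/CO[Si](c1ccccc1)(c1ccccc1)C(C)(C)C)[C@@H](O[Si](CC)(CC)CC)/C=C(\C(C)=C)C(C)(C)CCO[Si](CC)(CC)CC | intermediate
20 | (4E,6S,7Z)-9-(TBDPS-oxy)-3,3,7-trimethyl-4-(prop-1-en-2-yl)-6-(TES-oxy)nona-4,7-dienal | C/C(=C/CO[Si](c1ccccc1)(c1ccccc1)C(C)(C)C)[C@@H](O[Si](CC)(CC)CC)/C=C(\C(C)=C)C(C)(C)CC=O | intermediate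
21 | tert-butyl{[(2Z)-3-[(2S,6R,7aR)-4,4,7a-trimethyl-6-(TES-oxy)-2,4,5,6,7,7a-hexahydro-1-benzofuran-2-yl]but-2-en-1-yl]oxy}diphenylsilane | C/C(=C/CO[Si](c1ccccc1)(c1ccccc1)C(C)(C)C)[C@@H]1C=C2C(C)(C)C[C@@H](O[Si](CC)(CC)CC)C[C@@]2(C)O1 | intermediate
22 | (2S,6R,7aR)-2-[(2Z)-4-(TBDPS-oxy)but-2-en-2-yl]-4,4,7a-trimethyl-2,4,5,6,7,7a-hexahydro-1-benzofuran-6-ol | C/C(=C/CO[Si](c1ccccc1)(c1ccccc1)C(C)(C)C)[C@@H]1C=C2C(C)(C)C[C@@H](O)C[C@@]2(C)O1 | intermediate
23 | (2S,7aR)-2-[(2Z)-4-(TBDPS-oxy)but-2-en-2-yl]-4,4,7a-trimethyl-2,4,5,7a-tetrahydro-1-benzofuran-6(7H)-one | C/C(=C/CO[Si](c1ccccc1)(c1ccccc1)C(C)(C)C)[C@@H]1C=C2C(C)(C)CC(=O)C[C@@]2(C)O1 | intermediate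
24 | (2S,6S,7aR)-2-[(2Z)-4-(TBDPS-oxy)but-2-en-2-yl]-4,4,7a-trimethyl-2,4,5,6,7,7a-hexahydro-1-benzofuran-6-ol | C/C(=C/CO[Si](c1ccccc1)(c1ccccc1)C(C)(C)C)[C@@H]1C=C2C(C)(C)C[C@H](O)C[C@@]2(C)O1 | intermediate
25 | (2S,6S,7aR)-2-[(2Z)-4-hydroxybut-2-en-2-yl]-4,4,7a-trimethyl-2,4,5,6,7,7a-hexahydro-1-benzofuran-6-ol | C/C(=C/CO)[C@@H]1C=C2C(C)(C)C[C@H](O)C[C@@]2(C)O1 | intermediate
26 | (2Z)-3-[(2S,6S,7aR)-6-hydroxy-4,4,7a-trimethyl-2,4,5,6,7,7a-hexahydro-1-benzofuran-2-yl]but-2-enal | C/C(=C/C=O)[C@@H]1C=C2C(C)(C)C[C@H](O)C[C@@]2(C)O1 | intermediate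
27 | (2E,4E,6E)-2,7-dimethylocta-2,4,6-trienedial | O=C/C(C)=C/C=C/C=C(C)/C=O | starting material
28 | ethyl (2E,4E,6E,8E)-4,9-dimethyl-10-oxodeca-2,4,6,8-tetraenoate | O=C/C(C)=C/C=C/C=C(C)/C=C/C(=O)OCC | intermediate
29 | ethyl (2E,4E,6E,8E)-10-hydroxy-4,9-dimethyldeca-2,4,6,8-tetraenoate | OC/C(C)=C/C=C/C=C(C)/C=C/C(=O)OCC | intermediate
30 | ethyl (2E,4E,6E,8E)-10-bromo-4,9-dimethyldeca-2,4,6,8-tetraenoate | BrC/C(C)=C/C=C/C=C(C)/C=C/C(=O)OCC | intermediate
31 | ethyl (2E,4E,6E,8E)-10-(diethoxyphosphoryl)-4,9-dimethyldeca-2,4,6,8-tetraenoate | CCOP(=O)(OCC)C/C(C)=C/C=C/C=C(C)/C=C/C(=O)OCC | intermediate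
32 | sodium salt of the C10 carbanion of 31 | [Na+].CCOP(=O)(OCC)[CH-]/C(C)=C/C=C/C=C(C)/C=C/C(=O)OCC | intermediate
33 | ethyl (2E,4E,6E,8E,10E,12Z)-13-[(2S,6S,7aR)-6-hydroxy-4,4,7a-trimethyl-2,4,5,6,7,7a-hexahydro-1-benzofuran-2-yl]-4,9-dimethyltetradeca-2,4,6,8,10,12-hexaenoate | C/C(=C/C=C/C(C)=C/C=C/C=C(C)/C=C/C(=O)OCC)[C@@H]1C=C2C(C)(C)C[C@H](O)C[C@@]2(C)O1 | intermediate
34 | (2E,4E,6E,8E,10E,12Z)-13-[(2S,6S,7aR)-6-hydroxy-4,4,7a-trimethyl-2,4,5,6,7,7a-hexahydro-1-benzofuran-2-yl]-4,9-dimethyltetradeca-2,4,6,8,10,12-hexaen-1-ol | C/C(=C/C=C/C(C)=C/C=C/C=C(C)/C=C/CO)[C@@H]1C=C2C(C)(C)C[C@H](O)C[C@@]2(C)O1 | target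

## Step count and least certain steps

Total: 22 steps. Longest linear sequence: 16 steps (3, 4, 5, 6, 7, 8, 9, 10, 11, 12, 13, 14, 15, 16, 21, 22) from but-2-yn-1-ol; the alkyne branch (steps 1–2) and the phosphonate branch (steps 17–20) are shorter.

Step 11 (key step, new method). Most likely to go wrong: ionisation of the doubly allylic C8–O bond by the strong acid or by the silylium species, which would scramble C8 and degrade the diene. Next most likely are proton loss from the cation in place of oxygen capture, and poor facial selectivity if the catalyst pocket does not override the small bias of the preset C8. Should the cation live long enough to be captured axially, the C3 and C5 oxygens would come out trans; the route tolerates this because C3 is reset through 23, but the other catalyst antipode would then be needed to obtain 5R. Fallback by known reaction types, setting out from 20: Me2AlCl in CH2Cl2 at −78 °C should effect a type 2 carbonyl–ene cyclisation of the aldehyde onto the 1,1-disubstituted alkene to give 4-[(2S,3Z)-5-(TBDPS-oxy)-3-methyl-2-(TES-oxy)pent-3-en-1-ylidene]-5,5-dimethyl-3-methylidenecyclohexan-1-ol F1 as a mixture at the carbinol carbon. Buffered HF·pyridine would then free the C8 oxygen to give the diol F2. Hg(O2CCF3)2 in THF followed by NaBH4/NaOH would close the dihydrofuran by 5-exo oxymercuration–demercuration at the methylidene carbon, giving the bicyclic alcohol F3 as a mixture at C3 and C5. Dess–Martin oxidation removes the C3 centre and gives 23 together with its C5 epimer, the (2S,7aS)-ketone F4, which is separated by chromatography. The route is rejoined at 23.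

Step 9 (Negishi coupling). Most likely to go wrong: slow transmetalation and reductive elimination at C6, which is flanked by the quaternary C1 and the silyloxy-bearing C8, with reduction of the iodide or loss of alkene geometry on prolonged heating. Fallback with reversed roles, setting out from 12: hydroalumination as in step 7 gives alanate 13, whose alkenyl–aluminium bond is cross-coupled directly with 16 (ZnCl2, Pd(PPh3)4, THF, 50 °C), so that C6 is the nucleophile and no hindered iodide is needed. This should give (4E,6S,7Z)-9-(TBDPS-oxy)-3,3,7-trimethyl-4-(prop-1-en-2-yl)nona-4,7-diene-1,6-diol F5, which Et3SiCl/imidazole converts into 19. The route is rejoined at 19.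

Step 6 (asymmetric alkynylation). Most likely to go wrong: insufficient or reversed facial selectivity with a Z-configured, α-branched enal, and partial Z to E isomerisation of 10 at the Lewis acidic zinc centres. Fallback that sets C8 by reduction, setting out from 4 and 10: addition of zinc acetylide 11 without the chiral ligand gives the racemic alcohol methyl (7Z)-9-(TBDPS-oxy)-6-hydroxy-3,3,7-trimethylnon-7-en-4-ynoate F6. MnO2 oxidises it to methyl (7Z)-9-(TBDPS-oxy)-3,3,7-trimethyl-6-oxonon-7-en-4-ynoate F7. Corey–Bakshi–Shibata reduction with the (R)-2-methyl oxazaborolidine and catecholborane at −78 °C, in which the branched alkenyl group acts as the larger substituent, should give 12. The route is rejoined at 12.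

Step 10 (chemoselective Swern oxidation). Most likely to go wrong: loss of the secondary, doubly allylic TES ether alongside the primary one, or incomplete conversion of the primary ether at the low temperature needed to spare the secondary one. Fallback in two separate operations, setting out from 19: brief treatment with HF·pyridine/pyridine in THF at 0 °C cleaves only the primary ether and gives (4E,6S,7Z)-9-(TBDPS-oxy)-3,3,7-trimethyl-4-(prop-1-en-2-yl)-6-(TES-oxy)nona-4,7-dien-1-ol F8, and Dess–Martin periodinane with pyridine oxidises it to 20. The route is rejoined at 20.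

## Further compounds

F1 | step 11 | 4-[(2S,3Z)-5-(TBDPS-oxy)-3-methyl-2-(TES-oxy)pent-3-en-1-ylidene]-5,5-dimethyl-3-methylidenecyclohexan-1-ol (both C1 epimers, side chain cis to the methylidene-bearing carbon) | C/C(=C/CO[Si](c1ccccc1)(c1ccccc1)C(C)(C)C)[C@@H](O[Si](CC)(CC)CC)/C=C1\C(=C)CC(O)CC1(C)C
F2 | step 11 | 4-[(2S,3Z)-5-(TBDPS-oxy)-2-hydroxy-3-methylpent-3-en-1-ylidene]-5,5-dimethyl-3-methylidenecyclohexan-1-ol (both C1 epimers) | C/C(=C/CO[Si](c1ccccc1)(c1ccccc1)C(C)(C)C)[C@@H](O)/C=C1\C(=C)CC(O)CC1(C)C
F3 | step 11 | (2S)-2-[(2Z)-4-(TBDPS-oxy)but-2-en-2-yl]-4,4,7a-trimethyl-2,4,5,6,7,7a-hexahydro-1-benzofuran-6-ol (mixture at C6 and C7a) | C/C(=C/CO[Si](c1ccccc1)(c1ccccc1)C(C)(C)C)[C@@H]1C=C2C(C)(C)CC(O)CC2(C)O1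
F4 | step 11 | (2S,7aS)-2-[(2Z)-4-(TBDPS-oxy)but-2-en-2-yl]-4,4,7a-trimethyl-2,4,5,7a-tetrahydro-1-benzofuran-6(7H)-one | C/C(=C/CO[Si](c1ccccc1)(c1ccccc1)C(C)(C)C)[C@@H]1C=C2C(C)(C)CC(=O)C[C@]2(C)O1
F5 | step 9 | (4E,6S,7Z)-9-(TBDPS-oxy)-3,3,7-trimethyl-4-(prop-1-en-2-yl)nona-4,7-diene-1,6-diol | C/C(=C/CO[Si](c1ccccc1)(c1ccccc1)C(C)(C)C)[C@@H](O)/C=C(\C(C)=C)C(C)(C)CCO
F6 | step 6 | methyl (7Z)-9-(TBDPS-oxy)-6-hydroxy-3,3,7-trimethylnon-7-en-4-ynoate (racemic) | C/C(=C/CO[Si](c1ccccc1)(c1ccccc1)C(C)(C)C)C(O)C#CC(C)(C)CC(=O)OC
F7 | step 6 | methyl (7Z)-9-(TBDPS-oxy)-3,3,7-trimethyl-6-oxonon-7-en-4-ynoate | C/C(=C/CO[Si](c1ccccc1)(c1ccccc1)C(C)(C)C)C(=O)C#CC(C)(C)CC(=O)OC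
F8 | step 10 | (4E,6S,7Z)-9-(TBDPS-oxy)-3,3,7-trimethyl-4-(prop-1-en-2-yl)-6-(TES-oxy)nona-4,7-dien-1-ol | C/C(=C/CO[Si](c1ccccc1)(c1ccccc1)C(C)(C)C)[C@@H](O[Si](CC)(CC)CC)/C=C(\C(C)=C)C(C)(C)CCO
A1 | alternative 1 | (2R,5S)-2-methyl-2-(prop-2-en-1-yl)-5-[(triisopropylsilyl)ethynyl]dihydrofuran-3(2H)-one | CC(C)[Si](C(C)C)(C(C)C)C#C[C@@H]1CC(=O)[C@@](C)(CC=C)O1
A2 | alternative 1 | (5S)-2-diazo-5-(prop-2-en-1-yloxy)-7-(triisopropylsilyl)hept-6-yn-3-one | CC(C)[Si](C(C)C)(C(C)C)C#C[C@@H](OCC=C)CC(=O)C(C)=[N+]=[N-]
A3 | alternative 2 | ethyl (2Z)-3-[(2S,6S,7aR)-6-(tert-butyldimethylsilyloxy)-4,4,7a-trimethyl-2,4,5,6,7,7a-hexahydro-1-benzofuran-2-yl]but-2-enoate | C/C(=C/C(=O)OCC)[C@@H]1C=C2C(C)(C)C[C@H](O[Si](C)(C)C(C)(C)C)C[C@@]2(C)O1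
A4 | alternative 2 | ethyl (2Z,4E)-5-[(4R)-4-(tert-butyldimethylsilyloxy)-2,6,6-trimethylcyclohex-1-en-1-yl]-3-methylpenta-2,4-dienoate | CC1=C(/C=C/C(C)=C\C(=O)OCC)C(C)(C)C[C@H](O[Si](C)(C)C(C)(C)C)C1
A5 | alternative 2 | ethyl (2Z)-3-[(3R,7S,8aR)-7-(tert-butyldimethylsilyloxy)-5,5,8a-trimethyl-3,5,6,7,8,8a-hexahydro-1,2-benzodioxin-3-yl]but-2-enoate (5,8-endoperoxide) | C/C(=C/C(=O)OCC)[C@H]1C=C2C(C)(C)C[C@H](O[Si](C)(C)C(C)(C)C)C[C@@]2(C)OO1
A6 | alternative 3 | tert-butyl{[(2Z)-3-[(2S,6S,7aR)-6-(tert-butyldimethylsilyloxy)-4,4,7a-trimethyl-2,4,5,6,7,7a-hexahydro-1-benzofuran-2-yl]but-2-en-1-yl]oxy}dimethylsilane | C/C(=C/CO[Si](C)(C)C(C)(C)C)[C@@H]1C=C2C(C)(C)C[C@H](O[Si](C)(C)C(C)(C)C)C[C@@]2(C)O1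
A7 | alternative 3 | (2R,4S)-4-(tert-butyldimethylsilyloxy)-1-[(3Z)-5-(tert-butyldimethylsilyloxy)-3-methylpent-3-en-1-yn-1-yl]-2,6,6-trimethylcyclohexane-1,2-diol (either configuration at C1) | C/C(=C/CO[Si](C)(C)C(C)(C)C)C#CC1(O)C(C)(C)C[C@H](O[Si](C)(C)C(C)(C)C)C[C@@]1(C)O
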